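Numbering (azulene): C1 ketone, C2 CH2, C3 CH(iPr), C3a C-OH, C4, C5, C6(CH3)=C7, C8 CH-O-acyl, C8a C-CH3.
Cuts: the ester C-O; C8 carbinol back to the enone and then to an (8S) silyl ether; C1=O read as C1=CH2; then C1-C2 and C3a-C8a are cut together, which opens both rings to one chain; last C8-C8a and the cyclopropanol.
Enabling feature: the five-membered ring is a 3-hydroxy ketone. C2-C3-C3a is therefore the homoenolate of a C3a ketone (stored as a cyclopropanol, whose C2-C3a bond is not in the target), and C8a-C1 is the substituted end and the centre of an allene. The tether C4-C8 holds a (Z)-alkene that lets the ends meet.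
Forward: nerol gives C4-C8 with the (Z)-C6=C7 bond; a Kulinkovich reaction adds C2, C3 and the isopropyl group; allenylboration adds C8a, its methyl, C1 and =CH2; one cobalt-catalysed (3+2) event closes the five- and seven-membered rings together.
Stereochemistry: C3 comes from a titanium TADDOLate and a relay centre (8S) from a chiral phosphoric acid. With two independent catalysts, residual wrong enantiomer becomes separable diastereomer. Both centres steer C3a and C8a in the key step, and C8 is then reset to (8R) by oxidation and 3a-OH-directed reduction.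
The =CH2 helper masks the C1 ketone during the C8 correction and is cleaved in the last step.

Key step: step 11

Assumption: the facial sense of Ti[(R,R)-TADDOLate]2 in step 5 and of (R)-TRIP in step 9 is taken by analogy with the parent reactions; if either proves opposite, the mirror-image ligand or acid is used and nothing else changes.

Step 1
Reactants: 1 nerol
Product: 2 neryl tert-butyldiphenylsilyl ether
Conditions: TBDPSCl, imidazole, CH2Cl2, 0 °C to rt
Reagents that add atoms: tert-butyl(chloro)diphenylsilane, CC(C)(C)[Si](Cl)(c1ccccc1)c1ccccc1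
Why: Routine imidazole-promoted silyl ether formation on a primary allylic alcohol; the group withstands peracid, periodic acid, methanolic base and the Grignard reagent of steps 2 to 5, and the (Z)-alkene of nerol, the future C6=C7 bond, is not touched.

Step 2
Reactants: 2 neryl tert-butyldiphenylsilyl ether
Product: 3 6,7-epoxide of 2 (racemic at the oxirane CH)
Conditions: mCPBA (1.0 equiv), CH2Cl2, -20 to 0 °C
Reagents that add atoms: 3-chloroperbenzoic acid, OOC(=O)c1cccc(Cl)c1
Why: Prilezhaev epoxidation picks the electron-richer, unhindered isopropylidene alkene over the alkene deactivated by the allylic oxygen, as is well known for neryl and geranyl derivatives; the new stereocentre is racemic and is removed in step 3.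

Step 3
Reactants: 3 6,7-epoxide of 2
Product: 5 (4Z)-6-[(tert-butyldiphenylsilyl)oxy]-4-methylhex-4-enal, via vicinal diol 4 (not isolated)
Conditions: H5IO6, THF/Et2O, 0 °C
Reagents that add atoms: none
Why: Acid-promoted epoxide hydrolysis followed by Malaprade glycol cleavage in one flask removes three carbons and leaves the aldehyde carbon that becomes C3a, without touching the (Z)-alkene or the silyl ether.

Step 4
Reactants: 5 (4Z)-6-[(tert-butyldiphenylsilyl)oxy]-4-methylhex-4-enal
Product: 6 methyl (4Z)-6-[(tert-butyldiphenylsilyl)oxy]-4-methylhex-4-enoate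
Conditions: I2, KOH, MeOH, 0 °C
Reagents that add atoms: methanol, CO
Why: Oxidative esterification, in which hypoiodite oxidises the methyl hemiacetal faster than it can attack the trisubstituted alkene, gives the ester needed for cyclopropanol formation in one step.

Step 5
Reactants: 6 methyl (4Z)-6-[(tert-butyldiphenylsilyl)oxy]-4-methylhex-4-enoate, 7 (3-methylbutyl)magnesium bromide
Product: 8 (1S,2R)-1-{(3Z)-5-[(tert-butyldiphenylsilyl)oxy]-3-methylpent-3-en-1-yl}-2-(propan-2-yl)cyclopropan-1-ol (the two alkyl groups cis)
Conditions: 7 (3 equiv, slow addition), Ti[(R,R)-TADDOLate]2 (0.3 equiv, aryl = 3,5-(CF3)2C6H3), THF, -10 °C to rt; aq. NH4Cl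
Reagents that add atoms: none
Why: Enantioselective Kulinkovich cyclopropanation, in which the titanacyclopropane formed from two equivalents of 7 acts as a 1,2-dicarbanion on the ester, the usual preference places the two alkyl groups cis, and the C2-symmetric diolate ligands select the face so that the isopropyl-bearing carbon, the future C3, is (R).

Step 6
Reactants: 8 silyl-protected cyclopropanol
Product: 9 (1S,2R)-1-[(3Z)-5-hydroxy-3-methylpent-3-en-1-yl]-2-(propan-2-yl)cyclopropan-1-ol
Conditions: TBAF, AcOH, THF, 0 °C to rt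
Reagents that add atoms: none
Why: Fluoride-mediated desilylation, buffered with acetic acid so that the medium does not open the base-sensitive cyclopropanol.

Step 7
Reactants: 9 cyclopropanol allylic alcohol
Product: 10 (2Z)-5-[(1S,2R)-1-hydroxy-2-(propan-2-yl)cyclopropyl]-3-methylpent-2-enal
Conditions: SO3·pyridine, DMSO, Et3N, CH2Cl2, 0 °C
Reagents that add atoms: none
Why: Parikh-Doering oxidation runs by a two-electron alkoxysulfonium pathway, so the primary allylic alcohol is oxidised while the tertiary cyclopropanol, which is sensitive to one-electron oxidants, is left alone and the (Z)-geometry is kept.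

Step 8
Reactants: 11 prop-1-yn-1-yllithium, 12 2-(iodomethyl)-4,4,5,5-tetramethyl-1,3,2-dioxaborolane
Product: 14 2-(but-2-yn-1-yl)-4,4,5,5-tetramethyl-1,3,2-dioxaborolane, via boron ate complex 13 (not isolated)
Conditions: THF, -78 °C to rt
Reagents that add atoms: none
Why: Matteson-type homologation, in which the alkynyl group adds to boron and then migrates to carbon with loss of iodide, gives the propargylic boronate free of its allenyl isomer.

Step 9
Reactants: 10 (Z)-enal, 14 but-2-ynyl pinacol boronate
Product: 16 (1S,2R)-1-[(3Z,5S)-5-hydroxy-3,6-dimethylocta-3,6,7-trien-1-yl]-2-(propan-2-yl)cyclopropan-1-ol, via O-boryl ether 15 (not isolated)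
Conditions: (R)-TRIP (5 mol %), 4 Å MS, toluene, -30 °C; aq. NaHCO3
Reagents that add atoms: none
Why: Chiral phosphoric acid-catalysed allenylboration, in which the propargylic boronate reacts through a closed six-membered SE2' transition state so that only the allenyl carbinol forms, and the acid bound to a boronate oxygen and the formyl hydrogen directs attack to the Re face of the aldehyde to set the relay centre (8S).

Step 10
Reactants: 16 allenyl carbinol
Product: 17 (1S,2R)-1-{(3Z,5S)-5-[(tert-butyldimethylsilyl)oxy]-3,6-dimethylocta-3,6,7-trien-1-yl}-2-(propan-2-yl)cyclopropan-1-ol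
Conditions: TBSCl (1.1 equiv), imidazole, DMF, 0 °C to rt
Reagents that add atoms: tert-butyl(chloro)dimethylsilane, CC(C)(C)[Si](C)(C)Cl
Why: Selective silylation, since the secondary alcohol reacts with the chlorosilane well before the tertiary cyclopropanol, takes away a second hydroxyl group that could bind cobalt and lose a β-hydrogen in the key step.

Step 11
Reactants: 17 cyclopropanol allene
Product: 20 (3R,3aS,8S,8aR)-8-[(tert-butyldimethylsilyl)oxy]-6,8a-dimethyl-1-methylidene-3-(propan-2-yl)-2,3,4,5,8,8a-hexahydroazulen-3a(1H)-ol, via cobalt homoenolate 18 (not isolated), via ten-membered allylcobalt ketone 19 (not isolated)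
Conditions: CoBr2 (10 mol %), dppe (11 mol %), Zn dust (30 mol %), DABCO (1 equiv), MeCN (0.01 M), 60 °C
Reagents that add atoms: none
Why: Proposed new method: monovalent cobalt (CoBr2, dppe, Zn) binds the cyclopropanol oxygen of 17, β-carbon elimination cuts the less substituted C2-C3a bond of the three-membered ring to give the primary cobalt homoenolate 18 with C3 untouched, the C2-Co bond adds across the terminal π-bond of the tethered allene at its central carbon (first new bond, C1-C2) to give the allylcobalt ketone 19, the substituted allyl terminus C8a then adds to the C3a carbonyl (second new bond, C3a-C8a), and proton exchange with fresh 17 releases 20. The closest known reaction types are the intermolecular cobalt-diphosphine-catalysed formal (3+2) annulation of cyclopropanols with allenes and the cobalt-catalysed reductive (3+2) coupling of enones with allenes; new here are the intramolecular mode, the 1,1-disubstituted allene terminus that becomes quaternary and the medium ring passed on the way. The first closure is a 10-exo carbometallation, helped by the (Z)-C6=C7 bond and by chelation of the homoenolate carbonyl to cobalt, and the second is a transannular carbonyl allylation (exo-trig at C=O) through a six-membered chair Co-O-C3a-C8a-C1-CH2 that divides the ten-membered ring into the five- and the seven-membered ring. The tether can hand C2 to the allene only from the side of C8, so on the allyl unit C8 ends cis to C2 and the methyl group cis to CH2Co, and in the closed chair this methyl group is axial and syn to the cobalt-bound oxygen, which fixes the cis ring fusion (8a-CH3 and 3a-OH on one face). The absolute face is set by two elements that reinforce each other, namely the C3 isopropyl group, which takes the convex side away from the tether (trans to C4), and C8, where the hydrogen eclipses the allyl C=C bond (allylic 1,3-strain) with the silyloxy group anti to the incoming carbonyl, so that (3R,8S)-17 should give (3aS,8aR)-20. The step needs ring opening at CH2 and not at CH(iPr), insertion before protonation or β-hydride elimination of 18, and attack by the substituted allyl terminus, which are secured by the steric bias of the cyclopropanol, by aprotic dilute conditions with the allene held close, and by cobalt resting on the unhindered CH2 terminus.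

Step 12
Reactants: 20 bicyclic silyl ether
Product: 21 (3R,3aS,8S,8aR)-6,8a-dimethyl-1-methylidene-3-(propan-2-yl)-2,3,4,5,8,8a-hexahydroazulene-3a,8(1H)-diol
Conditions: TBAF, THF, rt to 40 °C
Reagents that add atoms: none
Why: Fluoride desilylation of the secondary silyl ether, to which the tertiary alcohol and both alkenes are inert.

Step 13
Reactants: 21 (8S)-diol
Product: 22 (3R,3aS,8aS)-3a-hydroxy-6,8a-dimethyl-1-methylidene-3-(propan-2-yl)-2,3,3a,4,5,8a-hexahydroazulen-8(1H)-one
Conditions: DMP, CH2Cl2, 0 °C to rt
Reagents that add atoms: none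
Why: Dess-Martin oxidation of the secondary allylic alcohol under neutral conditions gives the enone and erases the relay centre, without retro-aldol cleavage of the β-hydroxy ketone and with the tertiary alcohol untouched (the C8a descriptor changes by priority only).

Step 14
Reactants: 22 β-hydroxy enone
Product: 23 (3R,3aS,8R,8aR)-6,8a-dimethyl-1-methylidene-3-(propan-2-yl)-2,3,4,5,8,8a-hexahydroazulene-3a,8(1H)-diol
Conditions: Me4NBH(OAc)3, MeCN/AcOH, -30 °C
Reagents that add atoms: none
Why: Evans-Saksena reduction, in which the 3a-hydroxyl group exchanges onto boron and delivers hydride within the molecule to the face of the C8 carbonyl that it occupies, which is also the convex face of the cis-fused bicycle, should give the 1,3-anti diol with the (8R) configuration by 1,2-reduction.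

Step 15
Reactants: 23 (8R)-diol, 24 4-methoxybenzoyl chloride
Product: 25 (3R,3aS,8R,8aR)-3a-hydroxy-6,8a-dimethyl-1-methylidene-3-(propan-2-yl)-1,2,3,3a,4,5,8,8a-octahydroazulen-8-yl 4-methoxybenzoate
Conditions: DMAP, Et3N, CH2Cl2, rt
Reagents that add atoms: none
Why: DMAP-catalysed acyl transfer distinguishes the secondary allylic alcohol from the tertiary ring-fusion alcohol on steric grounds.

Step 16
Reactants: 25 methylidene ester
Product: 27 target, (3R,3aS,8R,8aR)-3a-hydroxy-6,8a-dimethyl-1-oxo-3-(propan-2-yl)-1,2,3,3a,4,5,8,8a-octahydroazulen-8-yl 4-methoxybenzoate, via vicinal diol 26 (not isolated)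
Conditions: OsO4 (2 mol %), NaIO4, 2,6-lutidine, dioxane/H2O, rt
Reagents that add atoms: osmium tetroxide (oxygen carrier), O=[Os](=O)(=O)=O; sodium periodate (terminal oxygen source), [Na+].[O-]I(=O)(=O)=O
Why: Lemieux-Johnson cleavage, in which osmylation favours the sterically open 1,1-disubstituted exocyclic alkene next to the homoallylic 3a-hydroxyl group over the trisubstituted ring alkene deactivated by the allylic ester, and periodate cleaves the diol, unmasks the C1 ketone.

Compound list
1 | nerol, (2Z)-3,7-dimethylocta-2,6-dien-1-ol | CC(C)=CCC/C(C)=C\CO | starting material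
2 | neryl tert-butyldiphenylsilyl ether | CC(C)=CCC/C(C)=C\CO[Si](c1ccccc1)(c1ccccc1)C(C)(C)C | intermediate
3 | 6,7-epoxide of 2 (racemic) | CC1(C)OC1CC/C(C)=C\CO[Si](c1ccccc1)(c1ccccc1)C(C)(C)C | intermediate
4 | (6Z)-8-[(tert-butyldiphenylsilyl)oxy]-2,6-dimethyloct-6-ene-2,3-diol (racemic, not isolated) | CC(C)(O)C(O)CC/C(C)=C\CO[Si](c1ccccc1)(c1ccccc1)C(C)(C)C | intermediate
5 | (4Z)-6-[(tert-butyldiphenylsilyl)oxy]-4-methylhex-4-enal | O=CCC/C(C)=C\CO[Si](c1ccccc1)(c1ccccc1)C(C)(C)C | intermediate
6 | methyl (4Z)-6-[(tert-butyldiphenylsilyl)oxy]-4-methylhex-4-enoate | COC(=O)CC/C(C)=C\CO[Si](c1ccccc1)(c1ccccc1)C(C)(C)C | intermediate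
7 | (3-methylbutyl)magnesium bromide | CC(C)CC[Mg]Br | starting material
8 | (1S,2R)-1-{(3Z)-5-[(tert-butyldiphenylsilyl)oxy]-3-methylpent-3-en-1-yl}-2-(propan-2-yl)cyclopropan-1-ol | CC(C)(C)[Si](c1ccccc1)(c1ccccc1)OC/C=C(/C)CC[C@]1(O)C[C@@H]1C(C)C | intermediate
9 | (1S,2R)-1-[(3Z)-5-hydroxy-3-methylpent-3-en-1-yl]-2-(propan-2-yl)cyclopropan-1-ol | OC/C=C(/C)CC[C@]1(O)C[C@@H]1C(C)C | intermediate
10 | (2Z)-5-[(1S,2R)-1-hydroxy-2-(propan-2-yl)cyclopropyl]-3-methylpent-2-enal | O=C/C=C(/C)CC[C@]1(O)C[C@@H]1C(C)C | intermediate
11 | prop-1-yn-1-yllithium | [Li]C#CC | starting material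
12 | 2-(iodomethyl)-4,4,5,5-tetramethyl-1,3,2-dioxaborolane | ICB1OC(C)(C)C(C)(C)O1 | starting material
13 | lithium (iodomethyl)(prop-1-yn-1-yl)(pinacolato)borate (not isolated) | [Li+].CC#C[B-]1(CI)OC(C)(C)C(C)(C)O1 | intermediate
14 | 2-(but-2-yn-1-yl)-4,4,5,5-tetramethyl-1,3,2-dioxaborolane | CC#CCB1OC(C)(C)C(C)(C)O1 | intermediate
15 | O-pinacolboryl ether of 16 (not isolated) | C=C=C(C)[C@@H](OB1OC(C)(C)C(C)(C)O1)/C=C(/C)CC[C@]2(O)C[C@@H]2C(C)C | intermediate
16 | (1S,2R)-1-[(3Z,5S)-5-hydroxy-3,6-dimethylocta-3,6,7-trien-1-yl]-2-(propan-2-yl)cyclopropan-1-ol | C=C=C(C)[C@@H](O)/C=C(/C)CC[C@]1(O)C[C@@H]1C(C)C | intermediate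
17 | (1S,2R)-1-{(3Z,5S)-5-[(tert-butyldimethylsilyl)oxy]-3,6-dimethylocta-3,6,7-trien-1-yl}-2-(propan-2-yl)cyclopropan-1-ol | C=C=C(C)[C@@H](O[Si](C)(C)C(C)(C)C)/C=C(/C)CC[C@]1(O)C[C@@H]1C(C)C | intermediate
18 | cobalt homoenolate, open-chain ketone with C2-Co bond (diphosphine on cobalt not drawn, not isolated) | C=C=C(C)[C@@H](O[Si](C)(C)C(C)(C)C)/C=C(/C)CCC(=O)[C@H](C[Co])C(C)C | intermediate
19 | ten-membered allylcobalt ketone, C8 cis to C2 on the C1=C8a bond (diphosphine on cobalt not drawn, not isolated) | CC(C)(C)[Si](C)(C)O[C@H]1/C=C(C)\CCC(=O)[C@@H](C(C)C)C/C(C[Co])=C1/C | intermediate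
20 | (3R,3aS,8S,8aR)-8-[(tert-butyldimethylsilyl)oxy]-6,8a-dimethyl-1-methylidene-3-(propan-2-yl)-2,3,4,5,8,8a-hexahydroazulen-3a(1H)-ol | CC(C)(C)[Si](C)(C)O[C@H]1C=C(C)CC[C@]2(O)[C@@H](C(C)C)CC(=C)[C@]12C | intermediate
21 | (3R,3aS,8S,8aR)-6,8a-dimethyl-1-methylidene-3-(propan-2-yl)-2,3,4,5,8,8a-hexahydroazulene-3a,8(1H)-diol | O[C@H]1C=C(C)CC[C@]2(O)[C@@H](C(C)C)CC(=C)[C@]12C | intermediate
22 | (3R,3aS,8aS)-3a-hydroxy-6,8a-dimethyl-1-methylidene-3-(propan-2-yl)-2,3,3a,4,5,8a-hexahydroazulen-8(1H)-one | O=C1C=C(C)CC[C@]2(O)[C@@H](C(C)C)CC(=C)[C@]12C | intermediate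
23 | (3R,3aS,8R,8aR)-6,8a-dimethyl-1-methylidene-3-(propan-2-yl)-2,3,4,5,8,8a-hexahydroazulene-3a,8(1H)-diol | O[C@@H]1C=C(C)CC[C@]2(O)[C@@H](C(C)C)CC(=C)[C@]12C | intermediate
24 | 4-methoxybenzoyl chloride | COc1ccc(C(=O)Cl)cc1 | starting material
25 | (3R,3aS,8R,8aR)-3a-hydroxy-6,8a-dimethyl-1-methylidene-3-(propan-2-yl)-1,2,3,3a,4,5,8,8a-octahydroazulen-8-yl 4-methoxybenzoate | COc1ccc(C(=O)O[C@@H]2C=C(C)CC[C@]3(O)[C@@H](C(C)C)CC(=C)[C@]23C)cc1 | intermediate
26 | 1-hydroxy-1-(hydroxymethyl) derivative of 25, 1-OH on the face of the 3a-OH (not isolated) | COc1ccc(C(=O)O[C@@H]2C=C(C)CC[C@]3(O)[C@@H](C(C)C)C[C@](O)(CO)[C@]23C)cc1 | intermediate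
27 | (3R,3aS,8R,8aR)-3a-hydroxy-6,8a-dimethyl-1-oxo-3-(propan-2-yl)-1,2,3,3a,4,5,8,8a-octahydroazulen-8-yl 4-methoxybenzoate | COc1ccc(C(=O)O[C@@H]2C=C(C)CC[C@]3(O)[C@@H](C(C)C)CC(=O)[C@]23C)cc1 | target

Total step count: 16. Longest linear sequence: 15 (steps 1 to 7 and 9 to 16; step 8 is a one-step branch).

Steps most likely to fail

1. Step 11. The ten-membered carbometallation may be outrun by protonation or β-hydride elimination of the homoenolate, or by insertion between two molecules (oligomerisation). The fallback sets out from 7 and 14 and returns at 20. It makes the same two bonds between two molecules, a mode with direct precedent, and closes the seven-membered ring afterwards by metathesis.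
   - Methyl 4-methylpent-4-enoate is cyclopropanated with 7 under the conditions of step 5 to (1S,2R)-1-(3-methylbut-3-en-1-yl)-2-(propan-2-yl)cyclopropan-1-ol F1.
   - Acrolein is allenylated with 14 under the conditions of step 9 to (3S)-4-methylhexa-1,4,5-trien-3-ol F2, which is silylated with TBSCl and imidazole to tert-butyl(dimethyl){[(3S)-4-methylhexa-1,4,5-trien-3-yl]oxy}silane F3.
   - Intermolecular annulation of F1 with F3 (CoBr2, dppe, Zn, DABCO, MeCN) should pass through the same chair with the larger C8 side chain equatorial. It gives (1S,2R,5R)-2-{(1S)-1-[(tert-butyldimethylsilyl)oxy]prop-2-en-1-yl}-2-methyl-1-(3-methylbut-3-en-1-yl)-3-methylidene-5-(propan-2-yl)cyclopentan-1-ol F4.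
   - Ring-closing metathesis with the second-generation Grubbs catalyst in warm toluene joins the vinyl and the isopropenyl group to the C6=C7 bond of 20.

2. Step 5. Ligand exchange on titanium during the reaction may erode the enantioselectivity, and the branched Grignard reagent may react sluggishly. The fallback sets out from 6 and returns at 8, and it replaces asymmetric catalysis by a classical resolution.
   - The plain Kulinkovich reaction of 6 with 7 and Ti(OiPr)4 gives the racemic cis-cyclopropanol F5.
   - Esterification with (S)-2-methoxy-2-phenylacetic acid (DCC, DMAP) gives two diastereomeric esters that are separated by chromatography.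
   - The (S)-2-methoxy-2-phenylacetate of the (1S,2R)-cyclopropanol F6 is cleaved with DIBAL-H at low temperature to 8.

3. Step 16. Osmylation may also occur at the ring alkene, so that chemoselectivity is lost. The fallback sets out from 25 and returns at 27, and it replaces steric selection by hydroxyl direction.
   - Epoxidation with VO(acac)2 and tert-butyl hydroperoxide is directed by the homoallylic 3a-hydroxyl group to the exocyclic alkene and gives the spiro-epoxide of 25 with the oxirane oxygen on the face of the 3a-OH F7.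
   - H5IO6 opens F7 to diol 26 and cleaves it to 27.

Further compounds
F1 | step 11 | (1S,2R)-1-(3-methylbut-3-en-1-yl)-2-(propan-2-yl)cyclopropan-1-ol | C=C(C)CC[C@]1(O)C[C@@H]1C(C)C
F2 | step 11 | (3S)-4-methylhexa-1,4,5-trien-3-ol | C=C=C(C)[C@@H](O)C=C
F3 | step 11 | tert-butyl(dimethyl){[(3S)-4-methylhexa-1,4,5-trien-3-yl]oxy}silane | C=C=C(C)[C@@H](O[Si](C)(C)C(C)(C)C)C=C
F4 | step 11 | (1S,2R,5R)-2-{(1S)-1-[(tert-butyldimethylsilyl)oxy]prop-2-en-1-yl}-2-methyl-1-(3-methylbut-3-en-1-yl)-3-methylidene-5-(propan-2-yl)cyclopentan-1-ol | C=C[C@H](O[Si](C)(C)C(C)(C)C)[C@@]1(C)C(=C)C[C@H](C(C)C)[C@@]1(O)CCC(C)=C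
F5 | step 5 | racemic cis-1-{(3Z)-5-[(tert-butyldiphenylsilyl)oxy]-3-methylpent-3-en-1-yl}-2-(propan-2-yl)cyclopropan-1-ol | CC(C)C1CC1(O)CC/C(C)=C\CO[Si](c1ccccc1)(c1ccccc1)C(C)(C)C
F6 | step 5 | (1S,2R)-1-{(3Z)-5-[(tert-butyldiphenylsilyl)oxy]-3-methylpent-3-en-1-yl}-2-(propan-2-yl)cyclopropyl (2S)-2-methoxy-2-phenylacetate | CO[C@@H](c1ccccc1)C(=O)O[C@@]1(CC/C(C)=C\CO[Si](c2ccccc2)(c2ccccc2)C(C)(C)C)C[C@@H]1C(C)C
F7 | step 16 | spiro-epoxide of 25 at C1, oxirane oxygen on the face of the 3a-OH | COc1ccc(C(=O)O[C@@H]2C=C(C)CC[C@]3(O)[C@@H](C(C)C)C[C@]4(CO4)[C@]23C)cc1
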